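The lactone (ring C) is cut between its ring oxygen O1 and the aromatic carbon C8a, which turns the phloroglucinol ring A into a resorcinol. The precursor is an open-chain (S)-3,3-diarylpropanoic acid with C8a–H. That hydrogen is meta to the C5 and C7 oxygens and so out of reach of electrophilic chemistry. It is, however, the only C–H lying ortho to both the C8 ketone and the C4 side chain. A palladium-catalysed C–H lactonisation guided by ketone and carboxylate thus installs the third oxygen of ring A, closes ring C and fixes the 8-acyl rather than 6-acyl pattern in one operation. C4 comes from an asymmetric coumarin arylation.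

Key step: step 5

Numbering: target numbering is used throughout (O1, C2 carbonyl, C3, C4, C4a, C5 to C8, C8a). Ring A is the benzo ring, ring B the aryl group on C4, ring C the lactone. The target is (S) at C4.

Assumption: the known sense of induction of the Rh/SEGPHOS arylation of coumarins, (R)-ligand to (R)-4-arylchroman-2-one, is taken to hold for the 7-methoxy substrate. Both ligand antipodes are commercial.

Step 1
Reactants: 1 7-methoxycoumarin (herniarin); 2 4-methoxyphenylboronic acid
Product: 3 (S)-7-methoxy-4-(4-methoxyphenyl)chroman-2-one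
Conditions: Rh(acac)(C2H4)2 (3 mol %), (S)-SEGPHOS (3.3 mol %), excess 2, dioxane/H2O 10:1, 60 °C
Reagents that add atoms: none
Why: Hayashi–Miyaura asymmetric 1,4-addition, in which the aryl-rhodium species inserts the C3=C4 bond of the coumarin inside the chiral bisphosphine pocket and water protonates the enolate; since the (R)-ligand is known to give (R)-4-arylchroman-2-ones, the (S)-ligand should set C4 as (S).

Step 2
Reactants: 3 (S)-7-methoxy-4-(4-methoxyphenyl)chroman-2-one
Product: 5 methyl (S)-3-(2,4-dimethoxyphenyl)-3-(4-methoxyphenyl)propanoate, via ring-opened phenol ester 4 (not isolated)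
Conditions: K2CO3, MeI, MeOH/acetone, reflux
Reagents that add atoms: methanol, CO; iodomethane, CI
Why: Base-mediated methanolysis of the aryl lactone followed by Williamson O-methylation of the freed phenoxide traps the open form, blocks the future C5 oxygen for the rest of the route and leaves the non-acidic C4 methine untouched.

Step 3
Reactants: 5 methyl (S)-3-(2,4-dimethoxyphenyl)-3-(4-methoxyphenyl)propanoate; 6 3-phenylpropanoyl chloride
Product: 7 methyl (S)-3-[2,4-dimethoxy-5-(3-phenylpropanoyl)phenyl]-3-(4-methoxyphenyl)propanoate
Conditions: SnCl4 (2.2 equiv), CH2Cl2, −10 to 0 °C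
Reagents that add atoms: none
Why: Friedel–Crafts acylation should go to the future C8, which is para to one and ortho to the other methoxy group of ring A, far more nucleophilic than any carbon of ring B and less hindered than the carbon between the two methoxy groups, while the mild Lewis acid at low temperature keeps self-cyclisation of the acid chloride and ether cleavage slow.

Step 4
Reactants: 7 methyl (S)-3-[2,4-dimethoxy-5-(3-phenylpropanoyl)phenyl]-3-(4-methoxyphenyl)propanoate
Product: 8 (S)-3-[2,4-dimethoxy-5-(3-phenylpropanoyl)phenyl]-3-(4-methoxyphenyl)propanoic acid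
Conditions: LiOH, THF/H2O, rt; then 1 M HCl
Reagents that add atoms: lithium hydroxide, [Li+].[OH-]
Why: Saponification of an unhindered methyl ester, under which neither the aryl ketone nor the C4 methine is affected.

Step 5
Reactants: 8 (S)-3-[2,4-dimethoxy-5-(3-phenylpropanoyl)phenyl]-3-(4-methoxyphenyl)propanoic acid
Product: 10 (S)-5,7-dimethoxy-4-(4-methoxyphenyl)-8-(3-phenylpropanoyl)chroman-2-one, via seven-membered palladacycle 9 (not isolated)
Conditions: Pd(OAc)2 (10 mol %), N-acetylglycine (20 mol %), PhI(OAc)2 (1.5 equiv), KOAc (1 equiv), t-BuOH, 80 °C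
Reagents that add atoms: none
Why: Proposed new method: the potassium carboxylate of 8 binds divalent palladium and the C8 ketone oxygen, which turns away from the C7 methoxy group, completes a chelate that holds the metal over C8a–H, so that concerted metalation–deprotonation assisted by N-acetylglycine gives palladacycle 9, which PhI(OAc)2 oxidises to tetravalent palladium before C(sp2)–O reductive elimination joins the carboxylate oxygen to C8a and returns Pd(OAc)2. The closest known reaction types are the carboxylate-directed C–H activation/C–O cyclisation of arylacetic and biaryl-2-carboxylic acids under Pd(OAc)2/PhI(OAc)2 and the ketone-directed ortho-acyloxylation of aryl ketones; their merger on a 3,3-diarylpropanoic acid through a seven-membered chelate is what is new. Ring C closes as a six-membered lactone by contraction of the seven-membered palladacycle in the reductive elimination, with O1 delivered by the acid itself. No stereocentre is formed, and C4 should keep its (S) configuration because its methine hydrogen is neither acidic nor placed for β-hydride elimination from the aryl- and oxygen-bound metal. The step needs site selectivity for C8a–H over the ortho hydrogens of ring B and over C6–H, which is secured because only C8a–H is within reach of both donors, ring B being served by the carboxylate alone and C6–H by neither. It also needs the tethered carboxylate to win over acetate at tetravalent palladium, which chelation favours, and the methyl ethers keep the three phenol oxygens out of the oxidation and the C5 oxygen out of any alternative lactonisation.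

Step 6
Reactants: 10 (S)-5,7-dimethoxy-4-(4-methoxyphenyl)-8-(3-phenylpropanoyl)chroman-2-one
Product: 11 (S)-5,7-dihydroxy-4-(4-hydroxyphenyl)-8-(3-phenylpropanoyl)chroman-2-one (target)
Conditions: BBr3 (6 equiv), CH2Cl2, −78 °C to rt; brief quench with ice-water
Reagents that add atoms: none
Why: BBr3 demethylation cleaves the three aryl methyl ethers by bromide attack at the O-methyl carbons, so no nucleophile is offered to the lactone carbonyl, C4 is not involved and the 8-acyl lactone pattern should be kept.

Compound list
1 | 7-methoxycoumarin (herniarin, 7-methoxy-2H-chromen-2-one) | COc1ccc2ccc(=O)oc2c1 | starting material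
2 | 4-methoxyphenylboronic acid | COc1ccc(B(O)O)cc1 | starting material
3 | (S)-7-methoxy-4-(4-methoxyphenyl)chroman-2-one | O=C1C[C@@H](c2ccc(OC)cc2)c2ccc(OC)cc2O1 | intermediate
4 | methyl (S)-3-(2-hydroxy-4-methoxyphenyl)-3-(4-methoxyphenyl)propanoate (not isolated) | COC(=O)C[C@@H](c1ccc(OC)cc1)c1ccc(OC)cc1O | intermediate
5 | methyl (S)-3-(2,4-dimethoxyphenyl)-3-(4-methoxyphenyl)propanoate | COC(=O)C[C@@H](c1ccc(OC)cc1)c1ccc(OC)cc1OC | intermediate
6 | 3-phenylpropanoyl chloride (hydrocinnamoyl chloride) | O=C(Cl)CCc1ccccc1 | starting material
7 | methyl (S)-3-[2,4-dimethoxy-5-(3-phenylpropanoyl)phenyl]-3-(4-methoxyphenyl)propanoate | COC(=O)C[C@@H](c1ccc(OC)cc1)c1cc(C(=O)CCc2ccccc2)c(OC)cc1OC | intermediate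
8 | (S)-3-[2,4-dimethoxy-5-(3-phenylpropanoyl)phenyl]-3-(4-methoxyphenyl)propanoic acid | OC(=O)C[C@@H](c1ccc(OC)cc1)c1cc(C(=O)CCc2ccccc2)c(OC)cc1OC | intermediate
9 | seven-membered palladacycle of 8, divalent palladium bound to C8a and to the carboxylate oxygen, (S) at C4 (ketone oxygen and one further neutral donor not drawn; not isolated) | O=C1C[C@@H](c2ccc(OC)cc2)c2c(OC)cc(OC)c(C(=O)CCc3ccccc3)c2[Pd]O1 | intermediate
10 | (S)-5,7-dimethoxy-4-(4-methoxyphenyl)-8-(3-phenylpropanoyl)chroman-2-one | O=C1C[C@@H](c2ccc(OC)cc2)c2c(OC)cc(OC)c(C(=O)CCc3ccccc3)c2O1 | intermediate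
11 | (S)-5,7-dihydroxy-4-(4-hydroxyphenyl)-8-(3-phenylpropanoyl)chroman-2-one (CNP0383109.1) | O=C1C[C@@H](c2ccc(O)cc2)c2c(O)cc(O)c(C(=O)CCc3ccccc3)c2O1 | target

Total step count: 6. Longest linear sequence: 6 steps (1 to 3 to 5 to 7 to 8 to 10 to 11).

Steps most likely to fail

**1. Step 5 (proposed new method).**
- Palladation at the doubly flanked C8a–H may be slow.
- Acetate may outrun the tethered carboxylate in the reductive elimination.
- The trivalent iodine oxidant may attack the electron-rich rings or the ketone α-position.

The fallback sets out from 7 and comes back at 10, replacing steps 4 and 5 with known chemistry.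
- The known ketone-directed ortho-C–H hydroxylation of aryl ketones uses Pd(O2CCF3)2 (5 mol %) and PhI(O2CCF3)2 in 1,2-dichloroethane at 80 °C. It would oxygenate the same C8a–H with external trifluoroacetate to give methyl (S)-3-[4,6-dimethoxy-3-(3-phenylpropanoyl)-2-(trifluoroacetoxy)phenyl]-3-(4-methoxyphenyl)propanoate F1.
- Aqueous NaHCO3 work-up should hydrolyse this to methyl (S)-3-[2-hydroxy-4,6-dimethoxy-3-(3-phenylpropanoyl)phenyl]-3-(4-methoxyphenyl)propanoate F2.
- p-TsOH in toluene at reflux would then close the ring from the new phenol onto the ester to give 10. This is the only lactone possible, because the other ortho oxygen is a methyl ether.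

**2. Step 6.**
- The activated aryl lactone may open during demethylation or quench and reclose onto the freed C5 oxygen, which would transpose the acyl pattern.
- The hindered C5 ether may be cleaved incompletely.
- C4 may erode through reversible ipso-protonation of the very electron-rich ring A.

The fallback sets out from 7 and comes back at 11. It exchanges the protecting groups before the key step, so that the last operation is a neutral hydrogenolysis.
- BBr3 in CH2Cl2 is applied to 7, where ring A has only one ortho oxygen and is less electron-rich. Treatment with p-TsOH in toluene would then give (S)-7-hydroxy-4-(4-hydroxyphenyl)-6-(3-phenylpropanoyl)chroman-2-one F3.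
- K2CO3 and BnBr in MeOH/DMF would open and benzylate it to methyl (S)-3-[2,4-bis(benzyloxy)-5-(3-phenylpropanoyl)phenyl]-3-[4-(benzyloxy)phenyl]propanoate F4.
- LiOH in THF/H2O would give (S)-3-[2,4-bis(benzyloxy)-5-(3-phenylpropanoyl)phenyl]-3-[4-(benzyloxy)phenyl]propanoic acid F5.
- The conditions of step 5 would give (S)-5,7-bis(benzyloxy)-4-[4-(benzyloxy)phenyl]-8-(3-phenylpropanoyl)chroman-2-one F6.
- H2 (1 atm), Pd/C in EtOAc would release 11 without any nucleophile or acid present.

**3. Step 1.**
- Insertion into the donor-substituted, less electrophilic coumarin may be slow, so that protodeboronation consumes the boronic acid before conversion is complete.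

The fallback sets out from 1 and 2 and comes back at 3. It sets C4 by hydride delivery instead of aryl delivery.
- An oxidative Heck arylation with Pd(OAc)2 and 1,10-phenanthroline under O2 in DMF at 80 °C would give 7-methoxy-4-(4-methoxyphenyl)coumarin F7.
- A copper hydride asymmetric conjugate reduction would then give 3. It uses Cu(OAc)2, DTBM-SEGPHOS, (EtO)2MeSiH and t-BuOH in toluene. The ligand antipode is chosen for hydride delivery to the face that leaves C4 (S), and t-BuOH protonates the copper enolate before over-reduction.

Further compounds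
F1 | step 5 | methyl (S)-3-[4,6-dimethoxy-3-(3-phenylpropanoyl)-2-(trifluoroacetoxy)phenyl]-3-(4-methoxyphenyl)propanoate | COC(=O)C[C@@H](c1ccc(OC)cc1)c1c(OC)cc(OC)c(C(=O)CCc2ccccc2)c1OC(=O)C(F)(F)F
F2 | step 5 | methyl (S)-3-[2-hydroxy-4,6-dimethoxy-3-(3-phenylpropanoyl)phenyl]-3-(4-methoxyphenyl)propanoate | COC(=O)C[C@@H](c1ccc(OC)cc1)c1c(OC)cc(OC)c(C(=O)CCc2ccccc2)c1O
F3 | step 6 | (S)-7-hydroxy-4-(4-hydroxyphenyl)-6-(3-phenylpropanoyl)chroman-2-one | O=C1C[C@@H](c2ccc(O)cc2)c2cc(C(=O)CCc3ccccc3)c(O)cc2O1
F4 | step 6 | methyl (S)-3-[2,4-bis(benzyloxy)-5-(3-phenylpropanoyl)phenyl]-3-[4-(benzyloxy)phenyl]propanoate | COC(=O)C[C@@H](c1ccc(OCc2ccccc2)cc1)c1cc(C(=O)CCc2ccccc2)c(OCc2ccccc2)cc1OCc1ccccc1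
F5 | step 6 | (S)-3-[2,4-bis(benzyloxy)-5-(3-phenylpropanoyl)phenyl]-3-[4-(benzyloxy)phenyl]propanoic acid | OC(=O)C[C@@H](c1ccc(OCc2ccccc2)cc1)c1cc(C(=O)CCc2ccccc2)c(OCc2ccccc2)cc1OCc1ccccc1
F6 | step 6 | (S)-5,7-bis(benzyloxy)-4-[4-(benzyloxy)phenyl]-8-(3-phenylpropanoyl)chroman-2-one | O=C1C[C@@H](c2ccc(OCc3ccccc3)cc2)c2c(OCc3ccccc3)cc(OCc3ccccc3)c(C(=O)CCc3ccccc3)c2O1
F7 | step 1 | 7-methoxy-4-(4-methoxyphenyl)coumarin | COc1ccc(cc1)-c1cc(=O)oc2cc(OC)ccc12
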